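**Retrosynthetic overview**
1. Target 20 ⇐ Luche reduction at C9 ⇐ anisoylation of the C6 alcohol ⇐ hydroxyl-directed reduction at C6 of ene-dione 16.
2. 16 ⇐ oxidation/dehydrogenation of hydroxy ketone 15 ⇐ SmI2 opening of the C5–O bond of oxa-bridged ketone 14 ⇐ methyl cuprate addition to enone 13.
3. 13 ⇐ intramolecular oxidopyrylium–alkene [5+2] cycloaddition; the five- and seven-membered carbocycles close together and C1 is set from C4.
4. The pyrylium comes from the Achmatowicz product 10 of furyl diol 9 ⇐ 2-furyllithium + dioxolanone 5.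
5. 5 ⇐ Seebach alkylation of the pivalaldehyde acetal of (R)-2-hydroxy-3-methylbutanoic acid, which supplies the only purchased stereocentre (C4).

Assumption: (R)-2-hydroxy-3-methylbutanoic acid (the D-valine-derived catalogue acid) is taken as the cheap chiral starting material; locants C1–C10 in the text use daucane numbering (C1 = C–Me ring fusion, C4 = C(OH)iPr, C5 = CH ring fusion, C6 = C–O-aroyl, C8 = C–Me, C9 = CHOH).

**Route**

Step 1
Reactants: 1 (R)-2-hydroxy-3-methylbutanoic acid; 2 pivalaldehyde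
Product: 3 (2R,5R)-2-tert-butyl-5-(propan-2-yl)-1,3-dioxolan-4-one
Conditions: TsOH (cat.), H2SO4 (cat.), pentane, reflux, Dean–Stark; recrystallise
Reagents that add atoms: none
Why: Acid-catalysed acetalisation (Seebach dioxolanone) under thermodynamic control places tert-butyl cis to isopropyl, so the new acetal centre (2R) is dictated by the purchased (R) centre.

Step 2
Reactants: 3 (2R,5R)-2-tert-butyl-5-(propan-2-yl)-1,3-dioxolan-4-one; 4 4-iodo-2-methylbut-1-ene
Product: 5 (2R,5R)-2-tert-butyl-5-(3-methylbut-3-en-1-yl)-5-(propan-2-yl)-1,3-dioxolan-4-one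
Conditions: LDA (1.1 equiv), THF/DMPU, −78 °C; then 4, −78 → −30 °C
Reagents that add atoms: none
Why: Enolate alkylation with self-regeneration of the stereocentre: the planar lithium enolate is alkylated anti to tert-butyl, so the chain replaces H with retention and the future C4 is fixed as R.

Step 3
Reactants: 5 (2R,5R)-2-tert-butyl-5-(3-methylbut-3-en-1-yl)-5-(propan-2-yl)-1,3-dioxolan-4-one; 6 furan
Product: 9 (1RS,2R)-1-(furan-2-yl)-5-methyl-2-(propan-2-yl)hex-5-ene-1,2-diol, via 2-furyllithium 7 (not isolated), via furyl hydroxy ketone 8 (not isolated)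
Conditions: 6, n-BuLi, THF, 0 °C; then 5, −78 → 0 °C; then MeOH, NaBH4, 0 °C → rt
Reagents that add atoms: none
Why: Nucleophilic acyl substitution: 2-furyllithium adds once to the activated acylal carbonyl, methanol collapses the tetrahedral alkoxide to the hindered ketone and pivalaldehyde, and borohydride then gives the furfuryl alcohol, whose new carbinol centre is left as a mixture because it becomes sp2 in step 5.

Step 4
Reactants: 9 (1RS,2R)-1-(furan-2-yl)-5-methyl-2-(propan-2-yl)hex-5-ene-1,2-diol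
Product: 10 6-hydroxy-2-[(3R)-3-hydroxy-2,6-dimethylhept-6-en-3-yl]-2H-pyran-3(6H)-one (mixture of ring diastereomers)
Conditions: NBS (1.05 equiv), NaHCO3, THF/H2O 4:1, 0 °C
Reagents that add atoms: water, O
Why: Achmatowicz oxidative ring expansion: bromonium attack on the electron-rich furan outruns the isolated alkene at 0 °C and the secondary furfuryl hydroxyl closes the six-membered hemiacetal; both ring stereocentres are mixtures that are erased when the pyrylium forms.

Step 5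
Reactants: 10 6-hydroxy-2-[(3R)-3-hydroxy-2,6-dimethylhept-6-en-3-yl]-2H-pyran-3(6H)-one
Product: 13 (1S,2R,5R,7S)-2-hydroxy-5-methyl-2-(propan-2-yl)-11-oxatricyclo[5.3.1.0(1,5)]undec-8-en-10-one, via acetoxypyranone 11 (not isolated), via 3-oxidopyrylium ylide 12 (not isolated)
Conditions: Ac2O (1.2 equiv), DMAP (cat.), i-Pr2NEt (3 equiv), MeCN, 0 °C → rt; then 0.01 M, 80 °C
Reagents that add atoms: none
Why: Acetylation and E1cB loss of acetate give the 3-oxidopyrylium, which undergoes an intramolecular [5+2] cycloaddition with the tethered 1,1-disubstituted alkene; the three-atom tether must sit exo (C1–Me endo, anti to the oxygen bridge), and A(1,3) strain plus an OH···oxide hydrogen bond put the small C4–OH syn to the oxide and isopropyl anti to the incoming alkene, so C1–Me ends cis to C4–OH (C1 R, C5 and C9 bridged on the isopropyl face).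

Step 6
Reactants: 13 (1S,2R,5R,7S)-2-hydroxy-5-methyl-2-(propan-2-yl)-11-oxatricyclo[5.3.1.0(1,5)]undec-8-en-10-one
Product: 14 (1S,2R,5R,7S,8R)-2-hydroxy-5,8-dimethyl-2-(propan-2-yl)-11-oxatricyclo[5.3.1.0(1,5)]undecan-10-one
Conditions: Me2CuLi (3 equiv), Et2O/THF, −78 → −20 °C
Reagents that add atoms: lithium dimethylcuprate, [Li+].C[Cu-]C
Why: Cuprate conjugate addition to the bridged enone from the exo face (syn to the oxygen bridge, away from the endo C1 methyl) installs the C8 methyl and removes the enone conjugation; this C8 centre is temporary and is flattened again in step 8.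

Step 7
Reactants: 14 (1S,2R,5R,7S,8R)-2-hydroxy-5,8-dimethyl-2-(propan-2-yl)-11-oxatricyclo[5.3.1.0(1,5)]undecan-10-one
Product: 15 (3R,3aR,6R,7S,8aR)-3,7-dihydroxy-6,8a-dimethyl-3-(propan-2-yl)octahydroazulen-4(1H)-one
Conditions: SmI2 (2.5 equiv), THF/MeOH, −78 °C
Reagents that add atoms: none
Why: Samarium diiodide reduction of the now non-conjugated α-alkoxy ketone cleaves only the C5–O bond, freeing the C9 alkoxide with retention; protonation of the samarium enolate (C5 stays enolisable and can equilibrate) gives the trans-fused ketone with C5–H cis to isopropyl and C6 cis to the C4 hydroxyl.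

Step 8
Reactants: 15 (3R,3aR,6R,7S,8aR)-3,7-dihydroxy-6,8a-dimethyl-3-(propan-2-yl)octahydroazulen-4(1H)-one
Product: 16 (3R,3aR,8aR)-3-hydroxy-6,8a-dimethyl-3-(propan-2-yl)-1,2,3,3a,8,8a-hexahydroazulene-4,7-dione
Conditions: IBX (4 equiv), 4-methoxypyridine N-oxide (4 equiv), DMSO, 25 → 45 °C
Reagents that add atoms: none
Why: IBX oxidises the C9 carbinol and then dehydrogenates the resulting 1,4-diketone to the ene-dione; C7=C8 is the only possible position because C1 and C4 are quaternary, and the temporary C8 and C9 centres disappear.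

Step 9
Reactants: 16 (3R,3aR,8aR)-3-hydroxy-6,8a-dimethyl-3-(propan-2-yl)-1,2,3,3a,8,8a-hexahydroazulene-4,7-dione
Product: 17 (1R,3aR,8S,8aS)-1,8-dihydroxy-3a,6-dimethyl-1-(propan-2-yl)-1,2,3,3a,8,8a-hexahydroazulen-5(4H)-one
Conditions: Me4NBH(OAc)3 (5 equiv), MeCN/AcOH 1:1, −30 → −20 °C
Reagents that add atoms: none
Why: Evans–Saksena hydroxyl-directed reduction: the C4 hydroxyl binds boron and delivers hydride intramolecularly to the β-ketone C6 only, giving the 1,3-anti diol (C6–OH trans to C4–OH, cis to H5), while the undirected C9 carbonyl is not reduced by triacetoxyborohydride.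

Step 10
Reactants: 17 (1R,3aR,8S,8aS)-1,8-dihydroxy-3a,6-dimethyl-1-(propan-2-yl)-1,2,3,3a,8,8a-hexahydroazulen-5(4H)-one; 18 4-methoxybenzoyl chloride
Product: 19 (3R,3aS,4S,8aR)-3-hydroxy-6,8a-dimethyl-7-oxo-3-(propan-2-yl)-1,2,3,3a,4,7,8,8a-octahydroazulen-4-yl 4-methoxybenzoate
Conditions: DMAP (0.2 equiv), Et3N, CH2Cl2, 0 °C → rt
Reagents that add atoms: none
Why: DMAP-catalysed acylation of the only secondary hydroxyl; the hindered tertiary C4 carbinol does not react and no stereocentre is touched.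

Step 11
Reactants: 19 (3R,3aS,4S,8aR)-3-hydroxy-6,8a-dimethyl-7-oxo-3-(propan-2-yl)-1,2,3,3a,4,7,8,8a-octahydroazulen-4-yl 4-methoxybenzoate
Product: 20 (3R,3aS,4S,7R,8aR)-3,7-dihydroxy-6,8a-dimethyl-3-(propan-2-yl)-1,2,3,3a,4,7,8,8a-octahydroazulen-4-yl 4-methoxybenzoate
Conditions: NaBH4, CeCl3·7H2O, MeOH, −78 °C
Reagents that add atoms: none
Why: Luche 1,2-reduction of the enone: hydride attacks C9 from the face opposite the pseudo-axial C1 methyl (1,3 to C9), which places the new hydroxyl cis to that methyl (9R) and leaves the aryl ester intact.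

**Compound list**
1 | (R)-2-hydroxy-3-methylbutanoic acid | CC(C)[C@@H](O)C(=O)O | starting material
2 | pivalaldehyde | CC(C)(C)C=O | starting material
3 | (2R,5R)-2-tert-butyl-5-(propan-2-yl)-1,3-dioxolan-4-one | CC(C)[C@H]1O[C@@H](C(C)(C)C)OC1=O | intermediate
4 | 4-iodo-2-methylbut-1-ene | C=C(C)CCI | starting material
5 | (2R,5R)-2-tert-butyl-5-(3-methylbut-3-en-1-yl)-5-(propan-2-yl)-1,3-dioxolan-4-one | CC(C)[C@@]1(CCC(C)=C)O[C@@H](C(C)(C)C)OC1=O | intermediate
6 | furan | c1ccoc1 | starting material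
7 | 2-furyllithium (formed in situ) | [Li]c1ccco1 | intermediate
8 | (2R)-1-(furan-2-yl)-2-hydroxy-5-methyl-2-(propan-2-yl)hex-5-en-1-one (formed in situ) | O=C(c1ccco1)[C@](O)(C(C)C)CCC(C)=C | intermediate
9 | (1RS,2R)-1-(furan-2-yl)-5-methyl-2-(propan-2-yl)hex-5-ene-1,2-diol | OC(c1ccco1)[C@](O)(C(C)C)CCC(C)=C | intermediate
10 | 6-hydroxy-2-[(3R)-3-hydroxy-2,6-dimethylhept-6-en-3-yl]-2H-pyran-3(6H)-one (ring diastereomers) | O=C1C=CC(O)OC1[C@](O)(C(C)C)CCC(C)=C | intermediate
11 | 6-[(3R)-3-hydroxy-2,6-dimethylhept-6-en-3-yl]-5-oxo-5,6-dihydro-2H-pyran-2-yl acetate (formed in situ) | CC(=O)OC1OC([C@](O)(C(C)C)CCC(C)=C)C(=O)C=C1 | intermediate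
12 | 2-[(3R)-3-hydroxy-2,6-dimethylhept-6-en-3-yl]pyrylium-3-olate (formed in situ) | [O-]c1ccc[o+]c1[C@](O)(C(C)C)CCC(C)=C | intermediate
13 | (1S,2R,5R,7S)-2-hydroxy-5-methyl-2-(propan-2-yl)-11-oxatricyclo[5.3.1.0(1,5)]undec-8-en-10-one (oxygen bridge C5–O–C9 on the isopropyl face, C1–Me on the opposite face) | O=C1C=C[C@@H]2C[C@@]3(C)CC[C@@](O)(C(C)C)[C@]13O2 | intermediate
14 | (1S,2R,5R,7S,8R)-2-hydroxy-5,8-dimethyl-2-(propan-2-yl)-11-oxatricyclo[5.3.1.0(1,5)]undecan-10-one | O=C1C[C@@H](C)[C@@H]2C[C@@]3(C)CC[C@@](O)(C(C)C)[C@]13O2 | intermediate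
15 | (3R,3aR,6R,7S,8aR)-3,7-dihydroxy-6,8a-dimethyl-3-(propan-2-yl)octahydroazulen-4(1H)-one | O=C1C[C@@H](C)[C@@H](O)C[C@@]2(C)CC[C@@](O)(C(C)C)[C@H]12 | intermediate
16 | (3R,3aR,8aR)-3-hydroxy-6,8a-dimethyl-3-(propan-2-yl)-1,2,3,3a,8,8a-hexahydroazulene-4,7-dione | O=C1C=C(C)C(=O)C[C@@]2(C)CC[C@@](O)(C(C)C)[C@H]12 | intermediate
17 | (1R,3aR,8S,8aS)-1,8-dihydroxy-3a,6-dimethyl-1-(propan-2-yl)-1,2,3,3a,8,8a-hexahydroazulen-5(4H)-one | O[C@H]1C=C(C)C(=O)C[C@@]2(C)CC[C@@](O)(C(C)C)[C@H]12 | intermediate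
18 | 4-methoxybenzoyl chloride | COc1ccc(C(Cl)=O)cc1 | starting material
19 | (3R,3aS,4S,8aR)-3-hydroxy-6,8a-dimethyl-7-oxo-3-(propan-2-yl)-1,2,3,3a,4,7,8,8a-octahydroazulen-4-yl 4-methoxybenzoate | COc1ccc(C(=O)O[C@H]2C=C(C)C(=O)C[C@@]3(C)CC[C@@](O)(C(C)C)[C@H]23)cc1 | intermediate
20 | (3R,3aS,4S,7R,8aR)-3,7-dihydroxy-6,8a-dimethyl-3-(propan-2-yl)-1,2,3,3a,4,7,8,8a-octahydroazulen-4-yl 4-methoxybenzoate | COc1ccc(C(=O)O[C@H]2C=C(C)[C@H](O)C[C@@]3(C)CC[C@@](O)(C(C)C)[C@H]23)cc1 | target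

**Step count and risks**
Total steps: 11. Longest linear sequence: 11 (1 → 20).

Steps most likely to fail:

Step 2. The hindered α-isopropyl enolate has to displace an unactivated homoallylic iodide, and E2 to isoprene and enolate decomposition compete. Fallback, from 3 back to 5: use conjugate addition instead of SN2. The lithium enolate of 3 is added to but-3-en-2-one (THF, −78 °C), again anti to tert-butyl, to give (2R,5R)-2-tert-butyl-5-(3-oxobutyl)-5-(propan-2-yl)-1,3-dioxolan-4-one F1. The methyl ketone is then methylenated chemoselectively with Ph3P=CH2 (THF, 0 °C) to reach 5.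

Step 5. The free tertiary hydroxyl next to the pyranone could capture the anomeric carbon as a bicyclic ketal before the ylide forms, and the facial selectivity rests on a conformational preference rather than a precedent for this exact substrate. Fallback, from 10 back to 13: 10 is acetylated and 11 is isolated. The tertiary hydroxyl is capped with N-(trimethylsilyl)imidazole to give 6-[(3R)-2,6-dimethyl-3-(trimethylsilyloxy)hept-6-en-3-yl]-5-oxo-5,6-dihydro-2H-pyran-2-yl acetate F2. DBU in MeCN at 60 °C generates 2-[(3R)-2,6-dimethyl-3-(trimethylsilyloxy)hept-6-en-3-yl]pyrylium-3-olate F3, which cyclises under steric control alone (small OSiMe3 syn to the oxide, isopropyl anti to the alkene) to the O-trimethylsilyl ether of 13 F4. K2CO3/MeOH removes the silyl group and gives 13.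

Step 8. The one-pot alcohol oxidation and dehydrogenation runs next to a tertiary β-hydroxy ketone that can dehydrate, and the ene-dione product is sensitive. Fallback, from 15 back to 19: introduce the alkene only after C6 has been reduced and acylated. Dess–Martin periodinane oxidises the C9 carbinol to (3R,3aR,6R,8aR)-3-hydroxy-6,8a-dimethyl-3-(propan-2-yl)octahydroazulene-4,7-dione F5. Me4NBH(OAc)3, directed by the C4 hydroxyl, reduces C6 to (1R,3aR,6R,8S,8aS)-1,8-dihydroxy-3a,6-dimethyl-1-(propan-2-yl)octahydroazulen-5(1H)-one F6. Acylation with 18 gives (3R,3aS,4S,6R,8aR)-3-hydroxy-6,8a-dimethyl-7-oxo-3-(propan-2-yl)decahydroazulen-4-yl 4-methoxybenzoate F7. Pd(TFA)2/DMSO-catalysed aerobic dehydrogenation (O2, AcOH, 80 °C), which can only desaturate C7–C8 because C1 is quaternary, then gives 19.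

**Further compounds**
F1 | step 2 | (2R,5R)-2-tert-butyl-5-(3-oxobutyl)-5-(propan-2-yl)-1,3-dioxolan-4-one | CC(C)[C@@]1(CCC(C)=O)O[C@@H](C(C)(C)C)OC1=O
F2 | step 5 | 6-[(3R)-2,6-dimethyl-3-(trimethylsilyloxy)hept-6-en-3-yl]-5-oxo-5,6-dihydro-2H-pyran-2-yl acetate | CC(=O)OC1OC([C@](O[Si](C)(C)C)(C(C)C)CCC(C)=C)C(=O)C=C1
F3 | step 5 | 2-[(3R)-2,6-dimethyl-3-(trimethylsilyloxy)hept-6-en-3-yl]pyrylium-3-olate | [O-]c1ccc[o+]c1[C@](O[Si](C)(C)C)(C(C)C)CCC(C)=C
F4 | step 5 | (1S,2R,5R,7S)-5-methyl-2-(propan-2-yl)-2-(trimethylsilyloxy)-11-oxatricyclo[5.3.1.0(1,5)]undec-8-en-10-one | O=C1C=C[C@@H]2C[C@@]3(C)CC[C@@](O[Si](C)(C)C)(C(C)C)[C@]13O2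
F5 | step 8 | (3R,3aR,6R,8aR)-3-hydroxy-6,8a-dimethyl-3-(propan-2-yl)octahydroazulene-4,7-dione | O=C1C[C@@H](C)C(=O)C[C@@]2(C)CC[C@@](O)(C(C)C)[C@H]12
F6 | step 8 | (1R,3aR,6R,8S,8aS)-1,8-dihydroxy-3a,6-dimethyl-1-(propan-2-yl)octahydroazulen-5(1H)-one | O[C@H]1C[C@@H](C)C(=O)C[C@@]2(C)CC[C@@](O)(C(C)C)[C@H]12
F7 | step 8 | (3R,3aS,4S,6R,8aR)-3-hydroxy-6,8a-dimethyl-7-oxo-3-(propan-2-yl)decahydroazulen-4-yl 4-methoxybenzoate | COc1ccc(C(=O)O[C@H]2C[C@@H](C)C(=O)C[C@@]3(C)CC[C@@](O)(C(C)C)[C@H]23)cc1
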